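**Retrosynthetic overview**

- The target is an 8,8'-linked diaryl ether of two coumarins with no stereocentre: unit A is 7-methoxycoumarin-8-yl and unit B is 5,7-dihydroxycoumarin-8-yl. The strategy rests on one feature: in each pyranone ring the C3=C4 bond is unsubstituted and lies between the aryl carbon C4a and the lactone carbonyl C2.
- Both C3=C4 bonds are cut by ring-closing metathesis, which leads back to the bis(2-vinylphenyl acrylate) 15 on the intact diaryl ether. Both pyranone rings are formed together, last, in step 9; only benzyl removal follows.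
- The two vinyl/acrylate pairs come from bisphenol 10 by twofold ortho-formylation, Wittig methylenation and O-acryloylation. Each phenol has only one free ortho carbon, the future C4a.
- The hindered C8–O–C8 ether comes from SNAr of phenol 5 on 2-fluoro-3-methoxybenzaldehyde 6. The activating formyl group is then turned into the O1 oxygen of unit A by Baeyer–Villiger oxidation.
- Phenol 5 is made from 2,4,6-trihydroxybenzaldehyde 1 by dibenzylation, MOM protection and Baeyer–Villiger oxidation.

Key step: step 9

**Route**

Step 1
Reactants: 1 2,4,6-trihydroxybenzaldehyde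
Product: 2 2,4-bis(benzyloxy)-6-hydroxybenzaldehyde
Conditions: BnBr (2.05 equiv), K2CO3, DMF, rt
Reagents that add atoms: benzyl bromide, BrCc1ccccc1
Why: Williamson etherification should stop at the dibenzyl ether because the last hydroxyl is hydrogen-bonded to the formyl group and is the least nucleophilic, so two equivalents of bromide alkylate only the 4-OH and one 2-OH.

Step 2
Reactants: 2 2,4-bis(benzyloxy)-6-hydroxybenzaldehyde
Product: 3 2,4-bis(benzyloxy)-6-(methoxymethoxy)benzaldehyde
Conditions: NaH, MOMCl, DMF, 0 °C to rt
Reagents that add atoms: chloromethyl methyl ether, COCCl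
Why: Irreversible deprotonation with NaH breaks the chelate and the sodium phenoxide is alkylated by the reactive α-chloro ether (Williamson-type acetal formation), giving an acid-labile group orthogonal to the benzyl ethers.

Step 3
Reactants: 3 2,4-bis(benzyloxy)-6-(methoxymethoxy)benzaldehyde
Product: 5 2,4-bis(benzyloxy)-6-(methoxymethoxy)phenol, via aryl formate 4 (not isolated)
Conditions: mCPBA, DCM, 0 °C to rt; aq. NaHCO3 wash; then K2CO3 (cat.), MeOH, rt, argon
Reagents that add atoms: meta-chloroperoxybenzoic acid, OOC(=O)c1cccc(Cl)c1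
Why: In this Baeyer–Villiger (Dakin-type) oxidation the 2,4,6-trioxygenated aryl group migrates in preference to hydride, so the aldehyde should give the aryl formate, which mild basic methanolysis cleaves without touching the MOM or benzyl ethers.

Step 4
Reactants: 5 2,4-bis(benzyloxy)-6-(methoxymethoxy)phenol; 6 2-fluoro-3-methoxybenzaldehyde
Product: 7 2-[2,4-bis(benzyloxy)-6-(methoxymethoxy)phenoxy]-3-methoxybenzaldehyde
Conditions: Cs2CO3, degassed DMF, 100 °C, argon
Reagents that add atoms: none
Why: Nucleophilic aromatic substitution (SNAr) should work because the cesium phenoxide adds at the fluorine-bearing carbon ortho to the formyl group, which stabilises the Meisenheimer adduct, and fluoride is then lost to give the tetra-ortho-substituted diaryl ether.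

Step 5
Reactants: 7 2-[2,4-bis(benzyloxy)-6-(methoxymethoxy)phenoxy]-3-methoxybenzaldehyde
Product: 10 3,5-bis(benzyloxy)-2-(2-hydroxy-6-methoxyphenoxy)phenol, via diaryl ether formate 8 (not isolated), via MOM-protected phenol 9 (not isolated)
Conditions: mCPBA, DCM, 0 °C to rt; aq. NaHCO3 wash; then HCl, MeOH–THF, 50 °C
Reagents that add atoms: meta-chloroperoxybenzoic acid, OOC(=O)c1cccc(Cl)c1
Why: A second Baeyer–Villiger oxidation, in which the ortho-aryloxy-substituted ring migrates, turns the formyl group into a formate, and acid methanolysis then removes first the labile formate and then the MOM acetal while benzyl and methyl ethers are stable.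

Step 6
Reactants: 10 3,5-bis(benzyloxy)-2-(2-hydroxy-6-methoxyphenoxy)phenol
Product: 11 4,6-bis(benzyloxy)-3-(3-formyl-2-hydroxy-6-methoxyphenoxy)-2-hydroxybenzaldehyde
Conditions: MgCl2, Et3N, (CH2O)n, MeCN, reflux; aq. HCl work-up
Reagents that add atoms: paraformaldehyde (formaldehyde), C=O
Why: In the magnesium-mediated Casnati–Skattebøl ortho-formylation each magnesium phenoxide delivers formaldehyde only to its ortho carbon and a second formaldehyde accepts hydride, and since each phenol has a single free ortho position the formyl groups should enter only at the two future C4a carbons.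

Step 7
Reactants: 11 4,6-bis(benzyloxy)-3-(3-formyl-2-hydroxy-6-methoxyphenoxy)-2-hydroxybenzaldehyde; 12 methyltriphenylphosphonium bromide
Product: 13 3,5-bis(benzyloxy)-2-(2-hydroxy-6-methoxy-3-vinylphenoxy)-6-vinylphenol
Conditions: MePPh3Br (6 equiv), KOtBu (6 equiv), THF, 0 °C to rt; neutral work-up, used at once
Reagents that add atoms: methyltriphenylphosphonium bromide, C[P+](c1ccccc1)(c1ccccc1)c1ccccc1.[Br-]
Why: Wittig methylenation with excess non-stabilised ylide tolerates the phenoxides formed in situ, as is established for salicylaldehydes, so both formyl groups should become vinyl groups.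

Step 8
Reactants: 13 3,5-bis(benzyloxy)-2-(2-hydroxy-6-methoxy-3-vinylphenoxy)-6-vinylphenol; 14 acryloyl chloride
Product: 15 2-[2-(acryloyloxy)-4,6-bis(benzyloxy)-3-vinylphenoxy]-3-methoxy-6-vinylphenyl acrylate
Conditions: acryloyl chloride (3 equiv), Et3N, DCM, 0 °C, trace BHT
Reagents that add atoms: acryloyl chloride, C=CC(=O)Cl
Why: O-acylation of the two phenols by the acid chloride with an amine base is fast at 0 °C, where conjugate addition to the acrylate and polymerisation of the electron-rich styrenes should not compete.

Step 9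
Reactants: 15 2-[2-(acryloyloxy)-4,6-bis(benzyloxy)-3-vinylphenoxy]-3-methoxy-6-vinylphenyl acrylate
Product: 16 5,7-bis(benzyloxy)-8-[(7-methoxy-2-oxo-2H-chromen-8-yl)oxy]-2H-chromen-2-one
Conditions: second-generation Grubbs catalyst RuCl2(=CHPh)(PCy3)(H2IMes) (10 mol%), toluene (0.005 M), 80 °C, argon sparge
Reagents that add atoms: none
Why: The ruthenium benzylidene should exchange onto a styrenyl CH=CH2 group (the electron-poor acrylate is a poor initiation site), the new aryl-substituted alkylidene adds across the neighbouring acrylate C=C in a [2+2] step, and cycloreversion of the ruthenacyclobutane releases the C3=C4 bond and a ruthenium methylidene that leaves as ethylene, after which the same cycle runs on the other ring. The closest known reaction is ring-closing metathesis of 2-vinylphenyl acrylates to coumarins with second-generation ruthenium carbenes, here run twice on one substrate. The pyranone of unit A closes by six-membered ring-closing metathesis that joins the vinyl carbon on C4a to the α-carbon of the acrylate on O1, and the pyranone of unit B closes in the same six-membered mode on the more hindered styrene flanked by the 5-benzyloxy group, which is why the run is heated. No stereocentre is formed, and the cis geometry of each new C3=C4 bond is enforced by the six-membered lactone. The step needs each vinyl group to pair with the acrylate on its own ring; the ortho relationship makes six-membered closure much faster than the nine- or ten-membered cross-ring closures, and high dilution with removal of ethylene should suppress intermolecular cross-metathesis.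

Step 10
Reactants: 16 5,7-bis(benzyloxy)-8-[(7-methoxy-2-oxo-2H-chromen-8-yl)oxy]-2H-chromen-2-one
Product: 17 5,7-dihydroxy-8-[(7-methoxy-2-oxo-2H-chromen-8-yl)oxy]-2H-chromen-2-one
Conditions: BCl3 (6 equiv), pentamethylbenzene (6 equiv), DCM, −78 °C; MeOH then H2O quench
Reagents that add atoms: none
Why: Lewis acid debenzylation with BCl3 ionises the benzyl–oxygen bonds and pentamethylbenzene traps the benzyl cations by Friedel–Crafts alkylation, which protects the phloroglucinol-type ring B from C-benzylation; at −78 °C the aryl methyl ether, the diaryl ether and both lactones should survive, and the C3=C4 bonds are not at risk as they would be under hydrogenolysis.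

**Compound list**

1 | 2,4,6-trihydroxybenzaldehyde | O=Cc1c(O)cc(O)cc1O | starting material
2 | 2,4-bis(benzyloxy)-6-hydroxybenzaldehyde | O=Cc1c(O)cc(OCc2ccccc2)cc1OCc1ccccc1 | intermediate
3 | 2,4-bis(benzyloxy)-6-(methoxymethoxy)benzaldehyde | O=Cc1c(OCOC)cc(OCc2ccccc2)cc1OCc1ccccc1 | intermediate
4 | 2,4-bis(benzyloxy)-6-(methoxymethoxy)phenyl formate (aryl formate, not isolated) | O=COc1c(OCOC)cc(OCc2ccccc2)cc1OCc1ccccc1 | intermediate
5 | 2,4-bis(benzyloxy)-6-(methoxymethoxy)phenol | Oc1c(OCOC)cc(OCc2ccccc2)cc1OCc1ccccc1 | intermediate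
6 | 2-fluoro-3-methoxybenzaldehyde | COc1cccc(C=O)c1F | starting material
7 | 2-[2,4-bis(benzyloxy)-6-(methoxymethoxy)phenoxy]-3-methoxybenzaldehyde | COCOc1cc(OCc2ccccc2)cc(OCc2ccccc2)c1Oc1c(OC)cccc1C=O | intermediate
8 | 2-[2,4-bis(benzyloxy)-6-(methoxymethoxy)phenoxy]-3-methoxyphenyl formate (diaryl ether formate, not isolated) | COCOc1cc(OCc2ccccc2)cc(OCc2ccccc2)c1Oc1c(OC)cccc1OC=O | intermediate
9 | 2-[2,4-bis(benzyloxy)-6-(methoxymethoxy)phenoxy]-3-methoxyphenol (MOM-protected phenol, not isolated) | COCOc1cc(OCc2ccccc2)cc(OCc2ccccc2)c1Oc1c(OC)cccc1O | intermediate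
10 | 3,5-bis(benzyloxy)-2-(2-hydroxy-6-methoxyphenoxy)phenol | COc1cccc(O)c1Oc1c(O)cc(OCc2ccccc2)cc1OCc1ccccc1 | intermediate
11 | 4,6-bis(benzyloxy)-3-(3-formyl-2-hydroxy-6-methoxyphenoxy)-2-hydroxybenzaldehyde | COc1ccc(C=O)c(O)c1Oc1c(O)c(C=O)c(OCc2ccccc2)cc1OCc1ccccc1 | intermediate
12 | methyltriphenylphosphonium bromide | C[P+](c1ccccc1)(c1ccccc1)c1ccccc1.[Br-] | starting material
13 | 3,5-bis(benzyloxy)-2-(2-hydroxy-6-methoxy-3-vinylphenoxy)-6-vinylphenol | COc1ccc(C=C)c(O)c1Oc1c(O)c(C=C)c(OCc2ccccc2)cc1OCc1ccccc1 | intermediate
14 | acryloyl chloride | C=CC(=O)Cl | starting material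
15 | 2-[2-(acryloyloxy)-4,6-bis(benzyloxy)-3-vinylphenoxy]-3-methoxy-6-vinylphenyl acrylate | C=CC(=O)Oc1c(C=C)ccc(OC)c1Oc1c(OCc2ccccc2)cc(OCc2ccccc2)c(C=C)c1OC(=O)C=C | intermediate
16 | 5,7-bis(benzyloxy)-8-[(7-methoxy-2-oxo-2H-chromen-8-yl)oxy]-2H-chromen-2-one | COc1ccc2ccc(=O)oc2c1Oc1c(OCc2ccccc2)cc(OCc2ccccc2)c2ccc(=O)oc12 | intermediate
17 | 5,7-dihydroxy-8-[(7-methoxy-2-oxo-2H-chromen-8-yl)oxy]-2H-chromen-2-one | COc1ccc2ccc(=O)oc2c1Oc1c(O)cc(O)c2ccc(=O)oc12 | target

**Step count and risks**

Total step count: 10. Longest linear sequence: 10 steps (1 to 17).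

Steps most likely to fail:

1. Step 9 (twofold ring-closing metathesis). The catalyst may load slowly onto the di-ortho-substituted styrene of ring B, so that only unit A closes, and the open vinyl or acrylate ends may then be lost to intermolecular cross-metathesis and oligomer formation. Fallback: set out from dialdehyde 11 and heat it with ethyl (triphenylphosphoranylidene)acetate in N,N-diethylaniline at reflux. Wittig olefination should give ethyl (E)-3-[4,6-bis(benzyloxy)-3-{3-[(E)-3-ethoxy-3-oxoprop-1-enyl]-2-hydroxy-6-methoxyphenoxy}-2-hydroxyphenyl]acrylate F1. In the same hot medium this should isomerise about each C=C and lactonise onto the neighbouring phenol with loss of ethanol, coming back to the route at 16. This is the classical salicylaldehyde-to-coumarin sequence and needs no metathesis.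

2. Step 4 (SNAr ether formation). Addition of the di-ortho-substituted phenoxide to a fluoride flanked by methoxy and formyl groups may be slow, so that air oxidation of the very electron-rich phenoxide overtakes substitution. Fallback: set out from phenol 5 and couple it with 2-bromo-3-methoxybenzaldehyde by copper-catalysed Ullmann O-arylation (CuI, picolinic acid, K3PO4, DMSO, 90 °C). The ortho-formyl group assists the copper insertion, and the sequence comes back to the route at 7. This fallback makes no new compound (F0).

3. Step 6 (twofold ortho-formylation). The reaction may stall after one formylation, or at the hydroxymethyl stage, because the neighbouring ether oxygens tie up the magnesium. Fallback: set out from bisphenol 10 and alkylate both phenols with allyl bromide and K2CO3 in acetone to give 1-(allyloxy)-2-[2-(allyloxy)-6-methoxyphenoxy]-3,5-bis(benzyloxy)benzene F2. Thermal aromatic Claisen rearrangement (N,N-diethylaniline, 190 °C) should move each allyl group to the only free ortho carbon and give 2-allyl-6-(3-allyl-2-hydroxy-6-methoxyphenoxy)-3,5-bis(benzyloxy)phenol F3. Double-bond migration with RuClH(CO)(PPh3)3 in toluene at 80 °C should give 3,5-bis(benzyloxy)-2-{2-hydroxy-6-methoxy-3-[(E)-prop-1-enyl]phenoxy}-6-[(E)-prop-1-enyl]phenol F4. Acryloyl chloride and Et3N should then give 2-{2-(acryloyloxy)-4,6-bis(benzyloxy)-3-[(E)-prop-1-enyl]phenoxy}-3-methoxy-6-[(E)-prop-1-enyl]phenyl acrylate F5. Ring-closing metathesis of F5 with second-generation Grubbs catalyst RuCl2(=CHPh)(PCy3)(H2IMes) in toluene at 80 °C, with loss of propene, comes back to the route at 16. This path also avoids the Wittig step and the sensitive vinylphenol 13.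

**Further compounds**

F1 | step 9 | ethyl (E)-3-[4,6-bis(benzyloxy)-3-{3-[(E)-3-ethoxy-3-oxoprop-1-enyl]-2-hydroxy-6-methoxyphenoxy}-2-hydroxyphenyl]acrylate | CCOC(=O)/C=C/c1ccc(OC)c(Oc2c(O)c(/C=C/C(=O)OCC)c(OCc3ccccc3)cc2OCc2ccccc2)c1O
F0 | step 4 | none | none
F2 | step 6 | 1-(allyloxy)-2-[2-(allyloxy)-6-methoxyphenoxy]-3,5-bis(benzyloxy)benzene | COc1cccc(OCC=C)c1Oc1c(OCC=C)cc(OCc2ccccc2)cc1OCc1ccccc1
F3 | step 6 | 2-allyl-6-(3-allyl-2-hydroxy-6-methoxyphenoxy)-3,5-bis(benzyloxy)phenol | COc1ccc(CC=C)c(O)c1Oc1c(O)c(CC=C)c(OCc2ccccc2)cc1OCc1ccccc1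
F4 | step 6 | 3,5-bis(benzyloxy)-2-{2-hydroxy-6-methoxy-3-[(E)-prop-1-enyl]phenoxy}-6-[(E)-prop-1-enyl]phenol | COc1ccc(/C=C/C)c(O)c1Oc1c(O)c(/C=C/C)c(OCc2ccccc2)cc1OCc1ccccc1
F5 | step 6 | 2-{2-(acryloyloxy)-4,6-bis(benzyloxy)-3-[(E)-prop-1-enyl]phenoxy}-3-methoxy-6-[(E)-prop-1-enyl]phenyl acrylate | C=CC(=O)Oc1c(/C=C/C)ccc(OC)c1Oc1c(OCc2ccccc2)cc(OCc2ccccc2)c(/C=C/C)c1OC(=O)C=C
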